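Ring A of the target is a fully substituted phloroglucinol ring in which C6 and C8 each lie ortho to a phenolic oxygen (O5, O7), and C2 has the configuration of natural (2S)-naringenin. Both aryl–CH2 bonds are therefore traced back to oxygen-bound 1,1-dimethylallyl groups: one heating operation, assisted by Eu(fod)3, moves the O5 and O7 tertiary allyl ethers by [3,3] shifts to C6 and C8 and frees both phenols while C2 stays untouched. The precursor is (S)-naringenin bearing 2-methylbut-3-en-2-yl ethers on O5 and O7 and a triisopropylsilyl ether on O4'. The ring B chromene is added last, by O4' propargylation and thermal cyclisation.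

Key step: step 5

Assumption: (S)-naringenin is taken as purchasable in high enantiomeric purity; C2 is never made, only preserved, so every base-mediated step is run cold and with the minimum of base.
Remark: O4' is carried as a TIPS ether rather than a TBS ether, because aryl TBS ethers are cleaved by DBU and by phenoxides in MeCN (the medium of step 3), whereas the aryl TIPS ether should survive and still fall to buffered fluoride.

Step 1
Reactants: 1 (S)-naringenin; 2 3-chloro-3-methylbut-1-yne
Product: 3 (2S)-5-hydroxy-2-(4-hydroxyphenyl)-7-(2-methylbut-3-yn-2-yloxy)chroman-4-one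
Conditions: 2 (1.1 equiv), DBU (1.1 equiv), CuCl2·2H2O (1 mol%), MeCN, −5 to 0 °C
Reagents that add atoms: 3-chloro-3-methylbut-1-yne (2), C#CC(C)(C)Cl
Why: Copper-catalysed O-propargylation (propargylic substitution of the tertiary chloride through a copper acetylide) should alkylate only O7, because one equivalent of DBU ionises the most acidic hydroxyl (para to C4=O) while O5–H is tied up in the hydrogen bond to the carbonyl and O4'–H is the weakest acid, and the cold, base-limited medium leaves C2 untouched.

Step 2
Reactants: 3 (2S)-5-hydroxy-2-(4-hydroxyphenyl)-7-(2-methylbut-3-yn-2-yloxy)chroman-4-one; 4 chlorotri(propan-2-yl)silane (TIPSCl)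
Product: 5 (2S)-5-hydroxy-7-(2-methylbut-3-yn-2-yloxy)-2-[4-(triisopropylsilyloxy)phenyl]chroman-4-one
Conditions: TIPSCl (1.2 equiv), imidazole (2.5 equiv), DMF, 0 °C to rt
Reagents that add atoms: chlorotri(propan-2-yl)silane (4), CC(C)[Si](Cl)(C(C)C)C(C)C
Why: Imidazole-promoted silylation of the free O4' phenol; the hydrogen-bonded, peri-hindered O5–H should not accept the bulky triisopropylsilyl group under these conditions.

Step 3
Reactants: 5 (2S)-5-hydroxy-7-(2-methylbut-3-yn-2-yloxy)-2-[4-(triisopropylsilyloxy)phenyl]chroman-4-one; 2 3-chloro-3-methylbut-1-yne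
Product: 6 (2S)-5,7-bis(2-methylbut-3-yn-2-yloxy)-2-[4-(triisopropylsilyloxy)phenyl]chroman-4-one
Conditions: 2 (3 equiv), DBU (3 equiv), CuCl2 (5 mol%), MeCN, 0 °C to rt
Reagents that add atoms: 3-chloro-3-methylbut-1-yne (2), C#CC(C)(C)Cl
Why: The same copper-catalysed O-propargylation, which is known to etherify hydrogen-bonded ortho-acylphenols when base and electrophile are used in excess, should now take the only free hydroxyl; the O4' silyl ether rules out quinone-methide opening of the pyranone ring and the cold medium keeps base-induced retro-oxa-Michael opening slow, so C2 should stay intact.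

Step 4
Reactants: 6 (2S)-5,7-bis(2-methylbut-3-yn-2-yloxy)-2-[4-(triisopropylsilyloxy)phenyl]chroman-4-one
Product: 7 (2S)-5,7-bis(2-methylbut-3-en-2-yloxy)-2-[4-(triisopropylsilyloxy)phenyl]chroman-4-one
Conditions: H2 (1 atm, stopped after 2 equiv), Pd/CaCO3 poisoned with Pb(OAc)2, quinoline, EtOAc, 0 °C to rt
Reagents that add atoms: none
Why: Lindlar-type semi-hydrogenation of both terminal alkynes over lead-poisoned palladium stops at the vinyl groups and leaves ketone, aryl ethers and silyl ether alone; work-up at or below room temperature on base-washed silica keeps the heat- and acid-labile tertiary allyl ethers from moving early.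

Step 5
Reactants: 7 (2S)-5,7-bis(2-methylbut-3-en-2-yloxy)-2-[4-(triisopropylsilyloxy)phenyl]chroman-4-one
Product: 9 (2S)-5,7-dihydroxy-6,8-bis(3-methylbut-2-enyl)-2-[4-(triisopropylsilyloxy)phenyl]chroman-4-one, via mono-shifted 6-prenyl phenol 8 (not isolated)
Conditions: Eu(fod)3 (fod = 6,6,7,7,8,8,8-heptafluoro-2,2-dimethyloctane-3,5-dionate; 10 mol%), PhCl, Ar, 60 °C, then 115 °C
Reagents that add atoms: none
Why: Each tertiary allyl aryl ether undergoes a concerted, chair-like [3,3] sigmatropic shift (aromatic Claisen rearrangement) that joins its terminal CH2 to the ortho ring carbon, and enolisation then restores the phenol, so a 1,1-dimethylallyl ether delivers an unbranched prenyl group. The closest known reactions are the thermal rearrangement of aryl 1,1-dimethylallyl ethers to ortho-prenylphenols and the Eu(fod)3-accelerated Claisen rearrangement of 5-O-allyl flavanones. No ring is closed and no stereocentre is formed; C2 is a spectator, and the neutral, aprotic medium offers no path to the chalcone that would racemise it. The selectivity needed is regiochemical: the O7 ether must not take C6 before the O5 ether has moved. Trivalent europium chelates C4=O and O5, which weakens the O5–C bond and lets this ether shift at 60 °C to C6, its only free ortho carbon (C4a is quaternary), to give 8, whose O7 ether at 115 °C has only C8 left. An early O7 shift should also prefer C8, because C6 is wedged between two tertiary alkoxy groups.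

Step 6
Reactants: 9 (2S)-5,7-dihydroxy-6,8-bis(3-methylbut-2-enyl)-2-[4-(triisopropylsilyloxy)phenyl]chroman-4-one
Product: 10 (2S)-5,7-dihydroxy-2-(4-hydroxyphenyl)-6,8-bis(3-methylbut-2-enyl)chroman-4-one
Conditions: TBAF (1.1 equiv), AcOH (1.5 equiv), THF, 0 °C
Reagents that add atoms: none
Why: Fluoride-mediated cleavage of the aryl silyl ether (desilylation driven by Si–F bond formation); acetic acid protonates the O4' phenoxide as it forms, so the base-triggered quinone-methide opening that would racemise C2 is avoided and the prenylphenols are untouched.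

Step 7
Reactants: 10 (2S)-5,7-dihydroxy-2-(4-hydroxyphenyl)-6,8-bis(3-methylbut-2-enyl)chroman-4-one; 2 3-chloro-3-methylbut-1-yne
Product: 11 (2S)-5,7-dihydroxy-6,8-bis(3-methylbut-2-enyl)-2-[4-(2-methylbut-3-yn-2-yloxy)phenyl]chroman-4-one
Conditions: 2 (1.3 equiv), DBU (2.2 equiv), CuCl2·2H2O (1 mol%), MeCN, −5 to 0 °C
Reagents that add atoms: 3-chloro-3-methylbut-1-yne (2), C#CC(C)(C)Cl
Why: Copper-catalysed O-propargylation once more; the bulky tertiary electrophile should take the unhindered O4' phenoxide, because O7 is flanked by two prenyl groups and O5 is hydrogen-bonded to C4=O and ortho-substituted, while the additional negative charge on ring A disfavours cleavage of the C2–O1 bond.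

Step 8
Reactants: 11 (2S)-5,7-dihydroxy-6,8-bis(3-methylbut-2-enyl)-2-[4-(2-methylbut-3-yn-2-yloxy)phenyl]chroman-4-one
Product: 14 (2S)-2-(2,2-dimethyl-2H-chromen-6-yl)-5,7-dihydroxy-6,8-bis(3-methylbut-2-enyl)chroman-4-one, via ortho-allenylphenol 12 (not isolated), via ortho-quinone methide 13 (not isolated)
Conditions: o-xylene (degassed), BHT (trace), Ar, 140 °C
Reagents that add atoms: none
Why: Thermal aromatic propargyl Claisen rearrangement to C3' followed by enolisation gives allenylphenol 12, a [1,5]-hydrogen shift from O4'–H to the central allene carbon gives ortho-quinone methide 13, and oxa-6π electrocyclisation closes the 2,2-dimethyl-2H-pyran; ring A has no free ortho carbon and the neutral medium leaves C2 and the prenyl groups alone.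

Compound list
1 | (S)-naringenin, (2S)-5,7-dihydroxy-2-(4-hydroxyphenyl)chroman-4-one | O=C1C[C@@H](c2ccc(O)cc2)Oc2cc(O)cc(O)c12 | starting material
2 | 3-chloro-3-methylbut-1-yne | C#CC(C)(C)Cl | starting material
3 | (2S)-5-hydroxy-2-(4-hydroxyphenyl)-7-(2-methylbut-3-yn-2-yloxy)chroman-4-one | O=C1C[C@@H](c2ccc(O)cc2)Oc2cc(OC(C)(C)C#C)cc(O)c12 | intermediate
4 | chlorotri(propan-2-yl)silane (TIPSCl) | CC(C)[Si](Cl)(C(C)C)C(C)C | starting material
5 | (2S)-5-hydroxy-7-(2-methylbut-3-yn-2-yloxy)-2-[4-(triisopropylsilyloxy)phenyl]chroman-4-one | O=C1C[C@@H](c2ccc(O[Si](C(C)C)(C(C)C)C(C)C)cc2)Oc2cc(OC(C)(C)C#C)cc(O)c12 | intermediate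
6 | (2S)-5,7-bis(2-methylbut-3-yn-2-yloxy)-2-[4-(triisopropylsilyloxy)phenyl]chroman-4-one | O=C1C[C@@H](c2ccc(O[Si](C(C)C)(C(C)C)C(C)C)cc2)Oc2cc(OC(C)(C)C#C)cc(OC(C)(C)C#C)c12 | intermediate
7 | (2S)-5,7-bis(2-methylbut-3-en-2-yloxy)-2-[4-(triisopropylsilyloxy)phenyl]chroman-4-one | C=CC(C)(C)Oc1cc(OC(C)(C)C=C)cc2c1C(=O)C[C@@H](c1ccc(O[Si](C(C)C)(C(C)C)C(C)C)cc1)O2 | intermediate
8 | (2S)-5-hydroxy-7-(2-methylbut-3-en-2-yloxy)-6-(3-methylbut-2-enyl)-2-[4-(triisopropylsilyloxy)phenyl]chroman-4-one | C=CC(C)(C)Oc1cc2c(c(O)c1CC=C(C)C)C(=O)C[C@@H](c1ccc(O[Si](C(C)C)(C(C)C)C(C)C)cc1)O2 | intermediate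
9 | (2S)-5,7-dihydroxy-6,8-bis(3-methylbut-2-enyl)-2-[4-(triisopropylsilyloxy)phenyl]chroman-4-one | CC(C)=CCc1c(O)c(CC=C(C)C)c2c(c1O)C(=O)C[C@@H](c1ccc(O[Si](C(C)C)(C(C)C)C(C)C)cc1)O2 | intermediate
10 | (2S)-5,7-dihydroxy-2-(4-hydroxyphenyl)-6,8-bis(3-methylbut-2-enyl)chroman-4-one (6,8-diprenylnaringenin) | CC(C)=CCc1c(O)c(CC=C(C)C)c2c(c1O)C(=O)C[C@@H](c1ccc(O)cc1)O2 | intermediate
11 | (2S)-5,7-dihydroxy-6,8-bis(3-methylbut-2-enyl)-2-[4-(2-methylbut-3-yn-2-yloxy)phenyl]chroman-4-one | CC(C)=CCc1c(O)c(CC=C(C)C)c2c(c1O)C(=O)C[C@@H](c1ccc(OC(C)(C)C#C)cc1)O2 | intermediate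
12 | (2S)-5,7-dihydroxy-2-[4-hydroxy-3-(3-methylbuta-1,2-dienyl)phenyl]-6,8-bis(3-methylbut-2-enyl)chroman-4-one | CC(C)=CCc1c(O)c(CC=C(C)C)c2c(c1O)C(=O)C[C@@H](c1ccc(O)c(C=C=C(C)C)c1)O2 | intermediate
13 | (2S)-5,7-dihydroxy-6,8-bis(3-methylbut-2-enyl)-2-[(3Z)-3-(3-methylbut-2-enylidene)-4-oxocyclohexa-1,5-dienyl]chroman-4-one | CC(C)=CCc1c(O)c(CC=C(C)C)c2c(c1O)C(=O)C[C@@H](C1=C/C(=C/C=C(C)C)C(=O)C=C1)O2 | intermediate
14 | (2S)-2-(2,2-dimethyl-2H-chromen-6-yl)-5,7-dihydroxy-6,8-bis(3-methylbut-2-enyl)chroman-4-one | CC(C)=CCc1c(O)c(CC=C(C)C)c2c(c1O)C(=O)C[C@@H](c1ccc3c(c1)C=CC(C)(C)O3)O2 | target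

Total step count: 8
Longest linear sequence: 8 steps (1 to 14)

Steps most likely to fail

First, step 5. The tertiary allyl ethers may ionise under Lewis acid or heat and be lost as isoprene, or the O7 group may shift into C6 before the O5 group has moved, which leaves the O5 ether without a free ortho carbon. The fallback gives up the sigmatropic logic for electrophilic aromatic substitution; it sets out from 1 and comes back to the route at 10. (S)-Naringenin would be C-prenylated directly on ring A with an excess of 2-methylbut-3-en-2-ol and BF3·OEt2 in dioxane at room temperature (Friedel–Crafts alkylation by the dimethylallyl cation, a known way to C-prenylated naringenins). The doubly alkylated product 10 would be separated from under-alkylated material, and its optical purity checked because a Lewis acid is present. No ether, no silyl group and no rearrangement are needed, at the price of regiocontrol.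

Second, step 3. Etherification of the hydrogen-bonded, peri-hindered O5–H may be sluggish, and the forcing basic medium may open the 5-O-alkylated flavanone by retro-oxa-Michael reaction and erode C2. The fallback etherifies O5 without base and sets out from 5, coming back at 9. A Mitsunobu reaction of 5 with allyl alcohol (PPh3, DIAD, THF, 0 °C to rt) should give (2S)-7-(2-methylbut-3-yn-2-yloxy)-5-(prop-2-enyloxy)-2-[4-(triisopropylsilyloxy)phenyl]chroman-4-one F1. Semi-hydrogenation of its single alkyne over Pd/CaCO3 poisoned with Pb(OAc)2 should give (2S)-7-(2-methylbut-3-en-2-yloxy)-5-(prop-2-enyloxy)-2-[4-(triisopropylsilyloxy)phenyl]chroman-4-one F2. The Eu(fod)3-assisted double shift, as in step 5, should then send the O5 allyl group to C6 and the O7 tertiary allyl group to C8, giving (2S)-5,7-dihydroxy-8-(3-methylbut-2-enyl)-6-(prop-2-enyl)-2-[4-(triisopropylsilyloxy)phenyl]chroman-4-one F3. Olefin cross-metathesis of the C6 allyl group with 2-methylbut-2-ene (second-generation Grubbs catalyst, CH2Cl2, 40 °C) should turn it into a prenyl group and return to the route at 9.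

Third, step 7. Ring A phenoxides may compete for the electrophile, conversion may stall because the base is held by the more acidic O7–H, or the flavanone may open under DBU. The fallback builds the pyran ring from the phenol and an enal instead of an O-propargyl ether; it sets out from 10 and comes back at 14. Heating 10 with 3-methylbut-2-enal, PhB(OH)2 and AcOH in toluene at reflux (Dean–Stark) should condense the aldehyde at C3' of ring B to the cyclic phenylboronate (2S)-5,7-dihydroxy-6,8-bis(3-methylbut-2-enyl)-2-[4-(2-methylprop-1-enyl)-2-phenyl-4H-1,3,2-benzodioxaborinin-6-yl]chroman-4-one F4 (not isolated, either configuration at the new carbon). F4 should fragment thermally to the ortho-quinone methide 13, which closes to 14. Ring A cannot take part because it has no free ortho carbon.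

Further compounds
F0 | step 5 | none | none
F1 | step 3 | (2S)-7-(2-methylbut-3-yn-2-yloxy)-5-(prop-2-enyloxy)-2-[4-(triisopropylsilyloxy)phenyl]chroman-4-one | C=CCOc1cc(OC(C)(C)C#C)cc2c1C(=O)C[C@@H](c1ccc(O[Si](C(C)C)(C(C)C)C(C)C)cc1)O2
F2 | step 3 | (2S)-7-(2-methylbut-3-en-2-yloxy)-5-(prop-2-enyloxy)-2-[4-(triisopropylsilyloxy)phenyl]chroman-4-one | C=CCOc1cc(OC(C)(C)C=C)cc2c1C(=O)C[C@@H](c1ccc(O[Si](C(C)C)(C(C)C)C(C)C)cc1)O2
F3 | step 3 | (2S)-5,7-dihydroxy-8-(3-methylbut-2-enyl)-6-(prop-2-enyl)-2-[4-(triisopropylsilyloxy)phenyl]chroman-4-one | C=CCc1c(O)c(CC=C(C)C)c2c(c1O)C(=O)C[C@@H](c1ccc(O[Si](C(C)C)(C(C)C)C(C)C)cc1)O2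
F4 | step 7 | (2S)-5,7-dihydroxy-6,8-bis(3-methylbut-2-enyl)-2-[4-(2-methylprop-1-enyl)-2-phenyl-4H-1,3,2-benzodioxaborinin-6-yl]chroman-4-one | CC(C)=CCc1c(O)c(CC=C(C)C)c2c(c1O)C(=O)C[C@@H](c1ccc3OB(c4ccccc4)OC(C=C(C)C)c3c1)O2
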